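**Retrosynthetic overview**
1. Feature: ring A carries CO2Me at C1, the diaryl ketone carbon at C2, OMe at C3 and OH at C5. This meta-dioxygenated benzoate is an eight-carbon chain: an oxalyl cap (ester carbon and ring C1), a pentane-2,4-dione unit (ring C6, C5, C4, C3, C2) and the aroyl carbon. The C3 oxygen is already methylated as an enol ether.
2. Endgame: the acetate is placed on one of the two equivalent ring-B phenols while the ring-A C5 phenol is silylated. Until then the ring-B phenols are carried as benzyl ethers.
3. Key disconnection: the ring-A C1–C2 bond. It is formed by intramolecular aldol attack of chain C7 on the C2 keto ester carbonyl of the open-chain triketo ester, followed by loss of water and enolisation.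
4. Chain assembly: the C7–C8 bond comes from acylating the dianion of the oxalylated methoxypentenone with the ring-B acid chloride. The C2–C3 bond comes from a Claisen condensation of the methoxypentenone with dimethyl oxalate.
5. Ring order: ring B is bought intact. Ring A is the only ring made, in step 6.

Key step: step 6

Assumption: the two open-chain 2,4-dioxo esters are drawn as keto tautomers although they should exist mainly as C2 enols, and (E)-4-methoxypent-3-en-2-one is taken as purchasable (otherwise it is one step from acetylacetone and trimethyl orthoformate).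

**Step 1**
Reactants: 1 2,6-dihydroxy-4-methylbenzoic acid
Product: 2 benzyl 2,6-bis(benzyloxy)-4-methylbenzoate
Conditions: BnBr (3.5 equiv), K2CO3 (4 equiv), DMF, 60 °C
Reagents that add atoms: benzyl bromide, BrCc1ccccc1
Why: Williamson ether synthesis and carboxylate O-alkylation run together, so both chelated phenols and the decarboxylation-prone acid are capped in one operation.

**Step 2**
Reactants: 2 benzyl 2,6-bis(benzyloxy)-4-methylbenzoate
Product: 3 2,6-bis(benzyloxy)-4-methylbenzoic acid
Conditions: KOH (10 equiv), EtOH/H2O, reflux; then 1 M HCl, 0 °C, to pH 3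
Reagents that add atoms: potassium hydroxide, [K+].[OH-]
Why: Saponification by acyl–oxygen cleavage needs heat because of the two ortho substituents, whereas the aryl benzyl ethers are inert to hydroxide.

**Step 3**
Reactants: 3 2,6-bis(benzyloxy)-4-methylbenzoic acid
Product: 4 2,6-bis(benzyloxy)-4-methylbenzoyl chloride
Conditions: (COCl)2 (1.5 equiv), DMF (cat.), CH2Cl2, 0 °C to rt; evaporate, use crude
Reagents that add atoms: oxalyl chloride, ClC(=O)C(=O)Cl
Why: Acid chloride formation through the chloroiminium salt from DMF (Vilsmeier-type activation) runs at or below room temperature, which spares the ortho benzyl ethers and supplies the most reactive acyl donor for a carbonyl flanked by two ortho substituents.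

**Step 4**
Reactants: 5 (E)-4-methoxypent-3-en-2-one; 6 dimethyl oxalate
Product: 8 methyl (E)-6-methoxy-2,4-dioxohept-5-enoate, via lithium dienolate 7 (not isolated)
Conditions: LiN(SiMe3)2 (1.05 equiv), THF, −78 °C; cannulate into 6 (1.5 equiv), THF, −78 to 0 °C; AcOH (1.1 equiv), then pH 6 phosphate buffer
Reagents that add atoms: none
Why: Kinetic deprotonation of a beta-alkoxy enone takes the alpha-prime (acetyl) methyl rather than the vinylogous one, and the crossed Claisen condensation of 7 with the non-enolisable diester, run by adding the enolate to excess 6 to avoid double condensation, is driven by formation of the stabilised diketo ester enolate, while the work-up free of mineral acid keeps 8 from closing to a 4-pyranone.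

**Step 5**
Reactants: 8 methyl (E)-6-methoxy-2,4-dioxohept-5-enoate; 4 2,6-bis(benzyloxy)-4-methylbenzoyl chloride
Product: 10 methyl (E)-8-[2,6-bis(benzyloxy)-4-methylphenyl]-6-methoxy-2,4,8-trioxooct-5-enoate, via dilithium trienediolate 9 (not isolated)
Conditions: 8 (2.0 equiv), LiN(iPr)2 (4.1 equiv), THF, −78 to −30 °C; 4 (1.0 equiv), THF, −78 to −40 °C; AcOH, −78 °C, then pH 6 phosphate buffer; use without acidic chromatography
Reagents that add atoms: none
Why: Terminal acylation of a 1,3-dicarbonyl dianion (vinylogous Claisen condensation): the first equivalent of base gives the C3 enolate, which also shields the keto ester end, the second removes a proton from the vinylogous C7 methyl, and the last-formed, least stabilised site of 9 attacks 4, with the second equivalent of 9 taking up the acidic C7–H of the product.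

**Step 6**
Reactants: 10 methyl (E)-8-[2,6-bis(benzyloxy)-4-methylphenyl]-6-methoxy-2,4,8-trioxooct-5-enoate
Product: 12 methyl 2-[2,6-bis(benzyloxy)-4-methylbenzoyl]-5-hydroxy-3-methoxybenzoate, via cyclohexenone aldol adduct 11 (not isolated)
Conditions: Et3N (1.5 equiv), MeOH, 0 to 40 °C; pH 5 citrate buffer work-up
Reagents that add atoms: none
Why: Et3N converts 10 into its monoanion, and proton shuttling in methanol gives access to the minor tautomer in which chain C7 (alpha to the aryl ketone, gamma to the C4 enone carbonyl) is the carbanion while C2 is a free keto ester carbonyl; C7 adds to C2 and forms the ring-A C1–C2 bond, after which aldol 11 loses water by E1cB and the C4 ketone (ring-A C5) enolises to the phenol, making the sequence irreversible. The closest known reaction types are the mild-base aldol aromatisation of poly-beta-carbonyl esters to resorcylates and the Knoevenagel condensation of C–H acids at C2 of acylpyruvates, as in Guareschi–Thorpe pyridone syntheses. Ring A closes in a 6-(enolexo)-exo-trig mode, for which the E enol ether already holds C4 and C7 cis, and the C7 dienolate lets any Z isomer rotate into place. The two stereocentres of 11 need no control because both become sp2 on aromatisation. Against the other six-membered aldol (C3 onto C8) stand the two ortho benzyloxy groups, which shield and electronically deactivate the aryl ketone, and the low nucleophilicity of the fully stabilised C3 enolate. The enol ether does not by itself exclude attack of the C2 enol oxygen on C6 with loss of methanol to give a 4-pyranone-2-carboxylate, but that path needs the neutral enol and acid, so the medium is kept basic (the C4 carbonyl is then part of an enolate and C6 is no acceptor), and methanol as solvent makes exchange at the ester and at C6 degenerate.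

**Step 7**
Reactants: 12 methyl 2-[2,6-bis(benzyloxy)-4-methylbenzoyl]-5-hydroxy-3-methoxybenzoate
Product: 13 methyl 2-[2,6-bis(benzyloxy)-4-methylbenzoyl]-5-[(tert-butyldimethylsilyl)oxy]-3-methoxybenzoate
Conditions: TBSCl (1.2 equiv), imidazole (2.5 equiv), DMF, rt
Reagents that add atoms: tert-butyldimethylsilyl chloride, CC(C)(C)[Si](C)(C)Cl
Why: Imidazole-promoted O-silylation meets a single free, unhindered and non-chelated phenol, so no selectivity question arises.

**Step 8**
Reactants: 13 methyl 2-[2,6-bis(benzyloxy)-4-methylbenzoyl]-5-[(tert-butyldimethylsilyl)oxy]-3-methoxybenzoate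
Product: 14 methyl 5-[(tert-butyldimethylsilyl)oxy]-2-(2,6-dihydroxy-4-methylbenzoyl)-3-methoxybenzoate
Conditions: H2 (1 atm), 10% Pd/C, EtOAc, rt
Reagents that add atoms: none
Why: Catalytic hydrogenolysis cleaves both aryl benzyl ethers, while the aryl silyl ether (aprotic solvent), the methyl ester and the crowded diaryl ketone should survive at atmospheric pressure.

**Step 9**
Reactants: 14 methyl 5-[(tert-butyldimethylsilyl)oxy]-2-(2,6-dihydroxy-4-methylbenzoyl)-3-methoxybenzoate
Product: 15 methyl 2-(2-acetoxy-6-hydroxy-4-methylbenzoyl)-5-[(tert-butyldimethylsilyl)oxy]-3-methoxybenzoate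
Conditions: Ac2O (1.05 equiv), pyridine, 0 °C
Reagents that add atoms: acetic anhydride, CC(=O)OC(C)=O
Why: Phenol O-acylation at either of the two symmetry-equivalent ring-B hydroxyls gives the same product, and after the first acetylation the remaining hydroxyl is locked in a strong hydrogen bond to the ketone and is less nucleophilic, so one equivalent in the cold should stop at the monoacetate.

**Step 10**
Reactants: 15 methyl 2-(2-acetoxy-6-hydroxy-4-methylbenzoyl)-5-[(tert-butyldimethylsilyl)oxy]-3-methoxybenzoate
Product: 16 penibenzophenone C, methyl 2-(2-acetoxy-6-hydroxy-4-methylbenzoyl)-5-hydroxy-3-methoxybenzoate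
Conditions: Bu4NF (1.1 equiv), AcOH (1.2 equiv), THF, 0 °C
Reagents that add atoms: none
Why: Fluoride-induced desilylation of an aryl silyl ether is fast at 0 °C, and the acetic acid buffer protonates the released phenoxide at once, so the aryl acetate should be neither cleaved nor transferred.

**Compound list**
1 | 2,6-dihydroxy-4-methylbenzoic acid | Cc1cc(O)c(C(=O)O)c(O)c1 | starting material
2 | benzyl 2,6-bis(benzyloxy)-4-methylbenzoate | Cc1cc(OCc2ccccc2)c(C(=O)OCc2ccccc2)c(OCc2ccccc2)c1 | intermediate
3 | 2,6-bis(benzyloxy)-4-methylbenzoic acid | Cc1cc(OCc2ccccc2)c(C(=O)O)c(OCc2ccccc2)c1 | intermediate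
4 | 2,6-bis(benzyloxy)-4-methylbenzoyl chloride | Cc1cc(OCc2ccccc2)c(C(=O)Cl)c(OCc2ccccc2)c1 | intermediate
5 | (E)-4-methoxypent-3-en-2-one | CO/C(C)=C/C(C)=O | starting material
6 | dimethyl oxalate | COC(=O)C(=O)OC | starting material
7 | lithium (E)-4-methoxypenta-1,3-dien-2-olate, formed in the flask | [Li+].CO/C(C)=C/C(=C)[O-] | intermediate
8 | methyl (E)-6-methoxy-2,4-dioxohept-5-enoate | COC(=O)C(=O)CC(=O)/C=C(/OC)C | intermediate
9 | dilithium 1,6-dimethoxy-1-oxohepta-2,4,6-triene-2,4-diolate, formed in the flask, enolate geometries undefined | [Li+].[Li+].COC(=O)C([O-])=CC([O-])=CC(=C)OC | intermediate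
10 | methyl (E)-8-[2,6-bis(benzyloxy)-4-methylphenyl]-6-methoxy-2,4,8-trioxooct-5-enoate | COC(=O)C(=O)CC(=O)/C=C(/OC)CC(=O)c1c(OCc2ccccc2)cc(C)cc1OCc1ccccc1 | intermediate
11 | methyl 2-[2,6-bis(benzyloxy)-4-methylbenzoyl]-1-hydroxy-3-methoxy-5-oxocyclohex-3-ene-1-carboxylate, formed in the flask, diastereomer mixture, both centres erased on aromatisation | COC(=O)C1(O)CC(=O)C=C(OC)C1C(=O)c1c(OCc2ccccc2)cc(C)cc1OCc1ccccc1 | intermediate
12 | methyl 2-[2,6-bis(benzyloxy)-4-methylbenzoyl]-5-hydroxy-3-methoxybenzoate | COC(=O)c1cc(O)cc(OC)c1C(=O)c1c(OCc2ccccc2)cc(C)cc1OCc1ccccc1 | intermediate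
13 | methyl 2-[2,6-bis(benzyloxy)-4-methylbenzoyl]-5-[(tert-butyldimethylsilyl)oxy]-3-methoxybenzoate | COC(=O)c1cc(O[Si](C)(C)C(C)(C)C)cc(OC)c1C(=O)c1c(OCc2ccccc2)cc(C)cc1OCc1ccccc1 | intermediate
14 | methyl 5-[(tert-butyldimethylsilyl)oxy]-2-(2,6-dihydroxy-4-methylbenzoyl)-3-methoxybenzoate | COC(=O)c1cc(O[Si](C)(C)C(C)(C)C)cc(OC)c1C(=O)c1c(O)cc(C)cc1O | intermediate
15 | methyl 2-(2-acetoxy-6-hydroxy-4-methylbenzoyl)-5-[(tert-butyldimethylsilyl)oxy]-3-methoxybenzoate | COC(=O)c1cc(O[Si](C)(C)C(C)(C)C)cc(OC)c1C(=O)c1c(O)cc(C)cc1OC(C)=O | intermediate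
16 | penibenzophenone C | COC(=O)c1cc(O)cc(OC)c1C(=O)c1c(O)cc(C)cc1OC(C)=O | target

**Total step count:** 10. **Longest linear sequence:** 9 (steps 1, 2, 3, 5, 6, 7, 8, 9, 10).

**Steps most likely to fail**

Step 6. The chain may close through oxygen instead of carbon: the C2 enol oxygen adds to C6 and methanol is lost. It may also rest as the unreactive C3 enolate, or fold in the opposite aldol sense.

The fallback builds ring A by cycloaddition. It sets out from 4 and comes back at 12.
- Reduction of 4 with LiAlH(OtBu)3 in THF at −78 °C should give 2,6-bis(benzyloxy)-4-methylbenzaldehyde F1.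
- Addition of lithiated methyl propiolate (LiN(iPr)2, THF, −78 °C) should give racemic methyl 4-[2,6-bis(benzyloxy)-4-methylphenyl]-4-hydroxybut-2-ynoate F2.
- MnO2 in CH2Cl2 should oxidise it to methyl 4-[2,6-bis(benzyloxy)-4-methylphenyl]-4-oxobut-2-ynoate F3.
- A Diels–Alder reaction of F3 with 1,1-dimethoxy-3-(trimethylsilyloxy)buta-1,3-diene (COC(OC)=CC(=C)O[Si](C)(C)C) in toluene joins the nucleophilic CH2 terminus of the diene to the alkyne carbon beta to the ketone, which is the one bearing CO2Me. This gives methyl 2-[2,6-bis(benzyloxy)-4-methylbenzoyl]-3,3-dimethoxy-5-(trimethylsilyloxy)cyclohexa-1,4-diene-1-carboxylate F4.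
- F4 aromatises by loss of methanol and is desilylated on dilute acid work-up to 12.

Step 5. Proton transfer from the acylated product to unreacted dianion, acylation on oxygen, or slow attack on the shielded acyl chloride may erode the coupling.

The fallback replaces acylation by addition and oxidation. It sets out from 4 and 8 and comes back at 10.
- 2,6-Bis(benzyloxy)-4-methylbenzaldehyde F1, made from 4 as described above, is added at −78 °C to dianion 9 generated from 8.
- This vinylogous aldol addition produces no new C–H acid and should give racemic methyl (E)-8-[2,6-bis(benzyloxy)-4-methylphenyl]-8-hydroxy-6-methoxy-2,4-dioxooct-5-enoate F5.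
- The electron-rich benzylic alcohol of F5 is then oxidised with MnO2 in CH2Cl2 to 10.

Step 9. Acetylation may run on to the diacetate or give a statistical spread.

The fallback differentiates the two ring-B oxygens before deprotection. It sets out from 13 and comes back at 15.
- MgBr2·OEt2 in toluene/Et2O with heating should cleave only one benzyl ether ortho to the ketone, because the magnesium phenoxide chelate formed first shuts down the second cleavage. The product is methyl 2-[2-(benzyloxy)-6-hydroxy-4-methylbenzoyl]-5-[(tert-butyldimethylsilyl)oxy]-3-methoxybenzoate F6.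
- Exhaustive acetylation (Ac2O, pyridine, DMAP) should give methyl 2-[2-acetoxy-6-(benzyloxy)-4-methylbenzoyl]-5-[(tert-butyldimethylsilyl)oxy]-3-methoxybenzoate F7.
- Hydrogenolysis (H2, 10% Pd/C, EtOAc) of the last benzyl ether should deliver 15.

**Further compounds**
F1 | step 6 | 2,6-bis(benzyloxy)-4-methylbenzaldehyde | Cc1cc(OCc2ccccc2)c(C=O)c(OCc2ccccc2)c1
F2 | step 6 | methyl 4-[2,6-bis(benzyloxy)-4-methylphenyl]-4-hydroxybut-2-ynoate (racemic) | COC(=O)C#CC(O)c1c(OCc2ccccc2)cc(C)cc1OCc1ccccc1
F3 | step 6 | methyl 4-[2,6-bis(benzyloxy)-4-methylphenyl]-4-oxobut-2-ynoate | COC(=O)C#CC(=O)c1c(OCc2ccccc2)cc(C)cc1OCc1ccccc1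
F4 | step 6 | methyl 2-[2,6-bis(benzyloxy)-4-methylbenzoyl]-3,3-dimethoxy-5-(trimethylsilyloxy)cyclohexa-1,4-diene-1-carboxylate | COC(=O)C1=C(C(=O)c2c(OCc3ccccc3)cc(C)cc2OCc2ccccc2)C(OC)(OC)C=C(O[Si](C)(C)C)C1
F5 | step 5 | methyl (E)-8-[2,6-bis(benzyloxy)-4-methylphenyl]-8-hydroxy-6-methoxy-2,4-dioxooct-5-enoate (racemic) | COC(=O)C(=O)CC(=O)/C=C(/OC)CC(O)c1c(OCc2ccccc2)cc(C)cc1OCc1ccccc1
F6 | step 9 | methyl 2-[2-(benzyloxy)-6-hydroxy-4-methylbenzoyl]-5-[(tert-butyldimethylsilyl)oxy]-3-methoxybenzoate | COC(=O)c1cc(O[Si](C)(C)C(C)(C)C)cc(OC)c1C(=O)c1c(O)cc(C)cc1OCc1ccccc1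
F7 | step 9 | methyl 2-[2-acetoxy-6-(benzyloxy)-4-methylbenzoyl]-5-[(tert-butyldimethylsilyl)oxy]-3-methoxybenzoate | COC(=O)c1cc(O[Si](C)(C)C(C)(C)C)cc(OC)c1C(=O)c1c(OC(C)=O)cc(C)cc1OCc1ccccc1
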